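In a one-step world where starting material leaves at a steady fractional pace, each equal stretch of time leaves the same fraction of what stood at its start, so successive gains of product shrink by one constant factor. We hold the epsilon run to that picture.

| setting | epsilon | beta | zeta | delta |
|---|---|---|---|---|
| starting material | 100 mM | 100 mM | 300 mM | 50.0 mM |
| partner | 110 mM | 110 mM | 110 mM | 36.0 mM |
| product |  | 30.0 mM |  |  |
| time |  |  |  | 23 min |

| epsilon run: time / min | epsilon run: [product] / mM | beta run: time / min | beta run: [product] / mM | zeta run: time / min | zeta run: [product] / mM |
|---|---|---|---|---|---|
| 4.6 | 26.6 | 4.6 | 56.7 | 4.6 | 61.7 |
| 9.2 | 37.6 | 9.2 | 65.5 | 9.2 | 83.6 |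
| 14 | 39.5 | 14 | 71.2 | 14 | 91.4 |
| 18 | 41.5 | 18 | 74.8 | 18 | 95.9 |
| 23 | 43.7 | 23 | 74.7 | 23 | 99.4 |

(scatter of a reading: 1 mM)

1. order of the initial rate in [starting material], near the charge of the epsilon run, the rate being that where two percent of its starting material are product (one fixed amount of product, the same in the runs compared)
2. product in the delta run at 23 min, as a share of the starting material charged

- Overall: starting material + partner -> product.
- Constant volume, constant temperature.
- A reading of a species includes what of it is bound.
- An order is taken over about fifteen percent of the charge, up and down.

The beta run, net of its added product, has made 26.7 mM at the first reading, where the epsilon run has 26.6 mM, so added product shows no effect on the early gain in these readings. The epsilon run gains 26.6 mM in its first 4.6 min and 11.0 mM in the next stretch of that length. We therefore reckon: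

fraction kept per stretch = second gain / first gain = 0.414

fade = ln(first gain / second gain) / stretch = 0.192 min⁻¹

level = first gain / (1 − fraction kept) = 45.4 mM

So, as read from these two gains, the epsilon curve starts at a slope of about 8.72 mM min⁻¹, its gap to the level halves every 3.61 min, and it has bent by 9.2 min, with 72.4 mM of the partner charge not turned into product. It then approaches the level; the last reading is 43.7 mM.

The level is 45.4% of the charge, so we split the fade into a main pace of 0.0871 min⁻¹ and the leak, the fractional pace per minute at which starting material goes without giving product:

leak = fade × (1 − share) = 0.105 min⁻¹

In the delta run, the partner is the limiting reagent by charge. The leak by itself keeps 8.94% of the starting material by 23 min, so we read the ceiling, main pace / (main pace + leak). With the partner held at its charge, a main pace proportional to partner gives 21.4%, and one proportional to its square root gives 32.2%.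

The forecast gives an order of 0.95 and, for the delta run, 25%. That share lies inside our range, but the forecast reaches it by its own road, “using the same time function”.

The simulation gives an order of 0.99 and, for the delta run, 28.1%.

    starting material + partner ⇌ intermediate, settled at all times (4.140 L mol⁻¹)
    starting material + partner → product (3.252 L mol⁻¹ min⁻¹)
    2 partner ⇌ idle reagent dimer, settled at all times (43.10 L mol⁻¹)
    starting material → decomposed substrate (0.1002 min⁻¹)

The forecast's 25% would be wrong if a run showed the delta flask without the path from starting material to decomposed substrate: there it gives 50.8% instead of 28.1%. Treating 28.1% as if it were the ceiling, our leak of 0.105 min⁻¹ gives the delta run a rough main pace of 0.0410 min⁻¹. Held steady for 23 min with the leak removed, that pace turns 61.1% of the starting material charged, and the delta run without the path reaches 50.8%.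

(Readings and results come from a simulation with constants of no real substance; the scatter is artificial.)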